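Readings and results are simulated with constants of no real substance, and the scatter is random.

The target comes slowly: 19.8 % after 40.0 min in Sunday's run and 17.2 % at that time in Tuesday's, which started at about ten times the concentration. Both runs climb at much the same pace, but what is asked is a concentration effect, and in these readings that shows only late on, as a correction you have to compute separately.

| flask | starting material | other conformer | remark | time |
|---|---|---|---|---|
| Sunday's | 0.0064 M | 0.25 equiv | run made earlier |  |
| Tuesday's | 0.074 M | 0.25 equiv | run made earlier |  |
| noon | 0.012 M | 0.250 equiv |  | 3.0 h |
| dawn | 0.030 M | 0.250 equiv |  | 3.0 h |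
| winter | 0.10 M | 0.250 equiv |  | 3.0 h |

| run | time / min | target / % | isomer of the product / % |
|---|---|---|---|
| Sunday's | 8.00 | 4.2 | 3.4 |
| Sunday's | 25.0 | 10.9 | 2.7 |
| Sunday's | 40.0 | 19.8 | 4.0 |
| Sunday's | 60.0 | 24.2 | 4.6 |
| Sunday's | 90.0 | 36.0 | 5.0 |
| Sunday's | 120 | 47.1 | 4.6 |
| Tuesday's | 20.0 | 8.7 | 0.8 |
| Tuesday's | 40.0 | 17.2 | 3.3 |
| Tuesday's | 60.0 | 26.2 | 4.1 |
| Tuesday's | 80.0 | 31.5 | 5.1 |
| Tuesday's | 120 | 41.4 | 7.3 |

(each reading ± 1 percentage point)

- share of target in all that became target or isomer of the product or side product for noon, dawn, winter, in this order
- how the row runs (rises all the way / rises, then falls / hardly changes / falls, then rises / falls all the way)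

- a species is counted by the starting material in it: one side product counts as two
- "hardly changes" means that all values lie within two and a half points (for a concentration: within two and a half percent of the largest)

In the first instants there is little to read. The isomer of the product stands at 3.4 % after 8.00 min on Sunday and 0.8 % after 20.0 min on Tuesday, and the scatter of a reading is 1 percentage point.

For the middle, I take the dilute Sunday run as the uncorrected flask. At 120 min it has 48.3 % unconverted. Assuming first-order decay, the converted share X at 3.0 h and the isomer's part Q of it are:

X = 66.4 %

Q = 5.91 %

Late on, the runs part. At 120 min Tuesday's target lies 5.7 points below Sunday's, a difference of two scattered readings. I assume that each side product takes one target and one starting material. Half of its count is then target lost directly, and the other half is starting material, of which about the Sunday yield, 47.1 %, would have become target by then. Dividing by the difference in concentration and scaling in proportion to time, a rough step, gives the side-product yield per unit of starting concentration at the asked time, λ: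

λ = 1.72 /M

The selectivity at starting concentration c is then S = one minus (Q + λc)/X:

noon: 88.0 %

dawn: 83.3 %

winter: 65.2 %

The forecast, reading Tuesday's curve as “starting material being lost to a second-order dimerisation”, gave 84 %, 79 % and 65 %, a row that falls all the way, lower than mine at noon and dawn.

The flask gives 86.9 %, 81.7 % and 65.9 %: the row falls all the way.

    other conformer → isomer of the product (k = 11.0 /h)
    starting material + target → side product (k = 1.70 /M/h)
    starting material → target (k = 0.320 /h)
    starting material ⇌ other conformer (K = 0.00250, k = 0.440 /h)

At noon the half-life of target by the side reaction alone, with concentrations as charged, is 34 h, long against the 3.0 h of the run. There λc gives 2.06 % side product, and the noon flask holds 2.69 % at 3.00 h. In the winter flask λc gives 17.2 %, and that flask holds 18.4 % at 3.00 h.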